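The quinone ring (C1, C2, C3, C4, C4a, C8a) is cut at C1–C8a and traced to a four-membered ring: a 4-aryl-4-hydroxy-2-methylcyclobut-2-enone whose four carbons become C1–C4. Heating opens this ring (4π) to an aryl vinylketene that closes (6π) onto the arene. The cyclobutenone thereby grows by C4a and C8a into the hydroquinone, which is oxidised in the same flask to the 2-methyl-1,4-naphthoquinone. The step exploits that C7, which carries the side chain, is para to C4a: the precursor is a para-substituted phenyl ring with equivalent ortho positions, so one regioisomer results. The complete chiral side chain (Sharpless epoxidation, Payne inversion, B-alkyl Suzuki coupling) is in place beforehand.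

Key step: step 10

Remark: naphthoquinone numbering is used (C1 = carbonyl next to C2–Me, side chain at C7). The ring carbinol centre of 19–21 forms without control, is drawn without configuration and vanishes in step 10.

Step 1
Reactants: 1 geraniol
Product: 2 (2S,3S)-2,3-epoxygeraniol
Conditions: Ti(OiPr)4 (5 mol %), L-(+)-DET (7 mol %), t-BuOOH, 4 Å MS, CH2Cl2, −20 °C
Reagents that add atoms: tert-butyl hydroperoxide, CC(C)(C)OO
Why: The Katsuki–Sharpless asymmetric epoxidation is directed by the allylic hydroxyl, so only the 2,3-alkene reacts, and the L-(+)-tartrate catalyst delivers oxygen to the face that gives the (2S,3S)-epoxide, which fixes the tertiary C–O stereocentre of the target.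

Step 2
Reactants: 2 (2S,3S)-2,3-epoxygeraniol
Product: 4 (3R,4S)-4,8-dimethylnona-1,7-diene-3,4-diol, via terminal epoxide 3 (not isolated)
Conditions: Me3SI (6 equiv), n-BuLi (5.5 equiv), THF, −10 °C to rt
Reagents that add atoms: trimethylsulfonium iodide (source of the ylide CH2), C[S+](C)C.[I-]
Why: Under the basic conditions the alkoxide of 2 equilibrates by Payne rearrangement, an intramolecular SN2 attack of the C1 oxygen on C2 that inverts this centre to the (R)-configuration needed for the acetate-bearing carbon, and only the unhindered terminal epoxide 3 is opened at its CH2 by dimethylsulfonium methylide, after which ylide-mediated loss of dimethyl sulfide gives the one-carbon-homologated allylic alcohol (sulfonium-ylide epoxide-to-allylic-alcohol homologation).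

Step 3
Reactants: 4 (3R,4S)-4,8-dimethylnona-1,7-diene-3,4-diol
Product: 5 (4S,5R)-2,2,4-trimethyl-4-(4-methylpent-3-en-1-yl)-5-vinyl-1,3-dioxolane
Conditions: 2,2-dimethoxypropane, PPTS (cat.), CH2Cl2, rt
Reagents that add atoms: 2,2-dimethoxypropane, COC(C)(C)OC
Why: Acid-catalysed transketalisation ties the vicinal diol into a five-membered acetonide that masks both hydroxyls against 9-BBN and organolithium reagents without touching either stereocentre.

Step 4
Reactants: 6 propyne; 7 4-bromobenzyl bromide
Product: 10 1-bromo-4-(pent-3-yn-1-yl)benzene, via 1,3-dilithiopropyne 8 (not isolated), via lithium acetylide 9 (not isolated)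
Conditions: 6, n-BuLi (2 equiv), TMEDA, Et2O–hexane, −78 to 0 °C; 7, −78 °C to rt; then MeI, THF–DMPU, 0 °C to rt
Reagents that add atoms: iodomethane, CI
Why: The propargylic carbon of 1,3-dilithiopropyne is the more nucleophilic site and is benzylated first (SN2), the remaining lithium acetylide is then methylated in the same flask, and neither carbanion should exchange the aryl bromide at low temperature.

Step 5
Reactants: 10 1-bromo-4-(pent-3-yn-1-yl)benzene
Product: 12 1-bromo-4-[(3E)-4-iodopent-3-en-1-yl]benzene, via alkenylzirconocene 11 (not isolated)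
Conditions: Cp2Zr(H)Cl (1.5 equiv), THF, rt to 40 °C; then I2, 0 °C
Reagents that add atoms: iodine, II
Why: Hydrozirconation with the Schwartz reagent is a syn addition that, under equilibration by a slight excess of reagent, should place zirconium on the less hindered methyl-bearing alkyne carbon, and iodinolysis with retention then gives the (E)-iodide with iodine trans to the arylethyl chain; any regioisomer is removed by chromatography.

Step 6
Reactants: 5 (4S,5R)-2,2,4-trimethyl-4-(4-methylpent-3-en-1-yl)-5-vinyl-1,3-dioxolane; 12 1-bromo-4-[(3E)-4-iodopent-3-en-1-yl]benzene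
Product: 14 (4S,5R)-5-[(3E)-6-(4-bromophenyl)-3-methylhex-3-en-1-yl]-2,2,4-trimethyl-4-(4-methylpent-3-en-1-yl)-1,3-dioxolane, via B-alkyl-9-BBN borane 13 (not isolated)
Conditions: 5, 9-BBN (1.2 equiv), THF, rt; then 12, PdCl2(dppf) (5 mol %), AsPh3, Cs2CO3, DMF–H2O, rt
Reagents that add atoms: none
Why: 9-BBN hydroborates only the monosubstituted alkene at its terminus, and the B-alkyl Suzuki–Miyaura coupling proceeds with retention at the alkenyl iodide, whose oxidative addition at room temperature is much faster than that of the aryl bromide, so the (E)-trisubstituted alkene forms and the bromide is kept.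

Step 7
Reactants: 15 diisopropyl squarate
Product: 17 3-isopropoxy-4-methylcyclobut-3-ene-1,2-dione, via methyllithium adduct 16 (not isolated)
Conditions: MeLi, THF, −78 °C; then aq. HCl, CH2Cl2, rt
Reagents that add atoms: methyllithium, [Li]C; water, O
Why: 1,2-Addition of MeLi to one squarate carbonyl, then acid-induced loss of the new hydroxyl assisted by the vinylogous isopropoxy group and hydrolysis of the oxocarbenium ion, is the standard route to 3-alkoxy-4-alkylcyclobutenediones.

Step 8
Reactants: 14 the aryl bromide from step 6; 17 3-isopropoxy-4-methylcyclobut-3-ene-1,2-dione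
Product: 19 4-hydroxy-3-isopropoxy-2-methyl-4-(4-R-phenyl)cyclobut-2-en-1-one (R = acetonide side chain of 14; both carbinol epimers), via aryllithium 18 (not isolated)
Conditions: 14, n-BuLi (1.05 equiv), THF, −78 °C; cannulated into 17 (1.2 equiv), THF, −78 °C; then H2O
Reagents that add atoms: none
Why: Bromine–lithium exchange is faster than any reaction with the acetal or the alkenes, and the aryllithium adds 1,2 to the carbonyl next to the isopropoxy-bearing carbon because the other carbonyl is deactivated as a vinylogous ester, which places the aryl carbinol diagonal to the methyl-bearing ring carbon; the new carbinol centre is not controlled and is lost later.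

Step 9
Reactants: 19 the cyclobutenone adduct from step 8
Product: 21 4-{4-[(3E,7R,8S)-7,8-dihydroxy-4,8,12-trimethyltrideca-3,11-dien-1-yl]phenyl}-4-hydroxy-2-methylcyclobut-2-en-1-one, via cyclobutenediol 20 (not isolated)
Conditions: DIBAL-H (3 equiv), CH2Cl2, −78 °C; then 1 M HCl, THF, 0 °C to rt
Reagents that add atoms: water, O
Why: In this Stork–Danheiser-type carbonyl transposition DIBAL-H reduces the vinylogous-ester carbonyl in 1,2-fashion and acid ionises only the new secondary allylic hydroxyl, since only that cation is stabilised by the isopropoxy group at the far allyl terminus, so hydrolysis puts the carbonyl next to the aryl carbinol and leaves H on the future C3, while the same aqueous acid cleaves the acetonide without breaking the C–O bonds at the two stereocentres.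

Step 10
Reactants: 21 the 4-aryl-4-hydroxy-2-methylcyclobutenone from step 9
Product: 24 7-[(3E,7R,8S)-7,8-dihydroxy-4,8,12-trimethyltrideca-3,11-dien-1-yl]-2-methylnaphthalene-1,4-dione, via vinylketene 22 (not isolated), via hydroquinone 23 (not isolated)
Conditions: p-xylene (0.01 M), 138 °C, Ar; then Ag2O, rt
Reagents that add atoms: none
Why: Heating opens the cyclobutenone by a conrotatory 4π electrocyclic reaction in which the C4 hydroxyl rotates outward (torquoselectivity of donor groups), so the aryl group ends up cis to the ketene in 22. The ketene carbon (future C1) then bonds to an ortho carbon of the arene (future C8a) in a thermal disrotatory 6π electrocyclisation, the only ring closure of the step, and tautomerisation gives hydroquinone 23, which Ag2O dehydrogenates to the quinone; this is the Moore–Liebeskind ring expansion of 4-aryl-4-hydroxycyclobutenones. The four-membered ring thus grows by the two arene carbons C4a and C8a into the six-membered quinone ring. No stereocentre is formed, and the uncontrolled carbinol centre of 21 is erased. Regioselectivity is needed in two respects and is built into the substrate: the two ortho positions of the para-substituted ring are equivalent, which puts the chain at C7, and the methyl sits on the carbon next to the ketene carbon, which puts it at C2. Neutral, dilute conditions should leave the two trisubstituted alkenes and the diol untouched and disfavour bimolecular capture of the ketene.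

Step 11
Reactants: 24 the quinone diol from step 10
Product: 25 chabrolonaphthoquinone B
Conditions: Ac2O (1.2 equiv), pyridine, DMAP (cat.), CH2Cl2, 0 °C
Reagents that add atoms: acetic anhydride, CC(=O)OC(C)=O
Why: Acylation discriminates the secondary from the hindered tertiary alcohol, so about one equivalent of anhydride should give the (R)-monoacetate with both stereocentres untouched.

Compound list
1 | geraniol | CC(C)=CCC/C(C)=C/CO | starting material
2 | (2S,3S)-2,3-epoxygeraniol | OC[C@@H]1O[C@@]1(C)CCC=C(C)C | intermediate
3 | (2S)-6-methyl-2-[(2R)-oxiran-2-yl]hept-5-en-2-ol (Payne isomer, formed in situ) | C1O[C@H]1[C@@](C)(O)CCC=C(C)C | intermediate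
4 | (3R,4S)-4,8-dimethylnona-1,7-diene-3,4-diol | O[C@H](C=C)[C@@](C)(O)CCC=C(C)C | intermediate
5 | (4S,5R)-2,2,4-trimethyl-4-(4-methylpent-3-en-1-yl)-5-vinyl-1,3-dioxolane | CC1(C)O[C@H](C=C)[C@@](C)(O1)CCC=C(C)C | intermediate
6 | propyne | CC#C | starting material
7 | 4-bromobenzyl bromide | BrCc1ccc(Br)cc1 | starting material
8 | 1,3-dilithiopropyne (formed in situ) | [Li]CC#C[Li] | intermediate
9 | lithium 4-(4-bromophenyl)but-1-yn-1-ide (formed in situ) | [Li]C#CCCc1ccc(Br)cc1 | intermediate
10 | 1-bromo-4-(pent-3-yn-1-yl)benzene | CC#CCCc1ccc(Br)cc1 | intermediate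
11 | (E)-alkenyl(chloro)zirconocene, Zr on the methyl-bearing carbon (formed in situ) | Cl[Zr](C1C=CC=C1)(C1C=CC=C1)/C(C)=C/CCc1ccc(Br)cc1 | intermediate
12 | 1-bromo-4-[(3E)-4-iodopent-3-en-1-yl]benzene | I/C(C)=C/CCc1ccc(Br)cc1 | intermediate
13 | B-alkyl-9-BBN from 5, boron on the former terminal vinyl carbon (formed in situ) | CC1(C)O[C@H](CCB2C3CCCC2CCC3)[C@@](C)(O1)CCC=C(C)C | intermediate
14 | (4S,5R)-5-[(3E)-6-(4-bromophenyl)-3-methylhex-3-en-1-yl]-2,2,4-trimethyl-4-(4-methylpent-3-en-1-yl)-1,3-dioxolane | CC1(C)O[C@H](CC/C(C)=C/CCc2ccc(Br)cc2)[C@@](C)(O1)CCC=C(C)C | intermediate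
15 | diisopropyl squarate | CC(C)OC1=C(OC(C)C)C(=O)C1=O | starting material
16 | 4-hydroxy-2,3-diisopropoxy-4-methylcyclobut-2-en-1-one (formed in situ) | CC(C)OC1=C(OC(C)C)C(C)(O)C1=O | intermediate
17 | 3-isopropoxy-4-methylcyclobut-3-ene-1,2-dione | CC(C)OC1=C(C)C(=O)C1=O | intermediate
18 | aryllithium from 14 (formed in situ) | CC1(C)O[C@H](CC/C(C)=C/CCc2ccc([Li])cc2)[C@@](C)(O1)CCC=C(C)C | intermediate
19 | 4-aryl-4-hydroxy-3-isopropoxy-2-methylcyclobut-2-en-1-one with the acetonide side chain (carbinol epimers) | CC1(C)O[C@H](CC/C(C)=C/CCc2ccc(cc2)C3(O)C(=O)C(C)=C3OC(C)C)[C@@](C)(O1)CCC=C(C)C | intermediate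
20 | 1-aryl-2-isopropoxy-3-methylcyclobut-2-ene-1,4-diol with the acetonide side chain (formed in situ) | CC1(C)O[C@H](CC/C(C)=C/CCc2ccc(cc2)C3(O)C(O)C(C)=C3OC(C)C)[C@@](C)(O1)CCC=C(C)C | intermediate
21 | 4-{4-[(3E,7R,8S)-7,8-dihydroxy-4,8,12-trimethyltrideca-3,11-dien-1-yl]phenyl}-4-hydroxy-2-methylcyclobut-2-en-1-one (carbinol epimers) | O[C@H](CC/C(C)=C/CCc1ccc(cc1)C2(O)C=C(C)C2=O)[C@@](C)(O)CCC=C(C)C | intermediate
22 | aryl(hydroxy)vinylketene, aryl cis to the ketene arm (formed in situ) | O[C@H](CC/C(C)=C/CCc1ccc(cc1)/C(O)=C\C(C)=C=O)[C@@](C)(O)CCC=C(C)C | intermediate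
23 | 7-[(3E,7R,8S)-7,8-dihydroxy-4,8,12-trimethyltrideca-3,11-dien-1-yl]-2-methylnaphthalene-1,4-diol (formed in situ) | O[C@H](CC/C(C)=C/CCc1ccc2c(O)cc(C)c(O)c2c1)[C@@](C)(O)CCC=C(C)C | intermediate
24 | 7-[(3E,7R,8S)-7,8-dihydroxy-4,8,12-trimethyltrideca-3,11-dien-1-yl]-2-methylnaphthalene-1,4-dione | O[C@H](CC/C(C)=C/CCc1ccc2c(c1)C(=O)C(C)=CC2=O)[C@@](C)(O)CCC=C(C)C | intermediate
25 | chabrolonaphthoquinone B | CC(=O)O[C@H](CC/C(C)=C/CCc1ccc2c(c1)C(=O)C(C)=CC2=O)[C@@](C)(O)CCC=C(C)C | target

Total steps: 11. Longest linear sequence: 8 (steps 1, 2, 3, 6, 8, 9, 10, 11).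

Steps most likely to fail

Step 2. The Payne equilibration of the lithium alkoxide may be slow. After ylide attack, the neighbouring tertiary alkoxide may displace dimethyl sulfide intramolecularly (cyclic ether formation) instead of the desired elimination. The fallback sets out from 2 and comes back at 4. Parikh–Doering oxidation (SO3·pyridine, DMSO, Et3N) gives the epoxy aldehyde F1, and Wittig methylenation (Ph3P=CH2, THF) gives the vinyl epoxide F2. Hydroxide (KOH, DMSO–H2O, 80 °C) then opens F2 by SN2 attack at the secondary allylic carbon, the tertiary carbon being blocked. This inverts the same centre as the Payne route and leads to 4.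

Step 9. The cyclobutene-1,2-diolate may undergo oxyanion-accelerated electrocyclic opening before the quench. Ionisation may take place at the benzylic carbinol. The tertiary side-chain alcohol may add to the prenyl alkene during the longer acid treatment needed for the acetonide. The fallback sets out from 19 and comes back at 24, and installs the C3 hydrogen after the ring expansion instead of before it. The fully substituted cyclobutenone 19 is ring-expanded as it is (p-xylene, reflux; Ag2O) to the isopropoxyquinone F3. The vinylogous ester is saponified (KOH, MeOH–H2O) to the hydroxyquinone F4, which is converted (Tf2O, pyridine) into the quinone triflate F5. This is reduced (Pd(PPh3)4, HCO2H, Et3N, then air) to the acetonide-protected quinone F6, and 1 M HCl–THF then gives 24.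

Step 10. The vinylketene may be captured by the free side-chain hydroxyls, or the minor inward-rotated isomer may lactonise through its own enol hydroxyl, instead of electrocyclising. The fallback sets out from 19 and comes back at 23, and runs the ring expansion on a fully masked substrate. DIBAL-H reduction followed by a brief treatment with aqueous oxalic acid hydrolyses only the enol ether and gives the acetonide cyclobutenone F7. Silylation of the ring carbinol (TMSOTf, 2,6-lutidine) gives the silyl ether F8, and thermolysis in p-xylene gives the monosilylated naphthalenediol F9. 1 M HCl–THF then removes silyl group and acetonide together to give 23, which is oxidised with Ag2O as in step 10.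

Further compounds
F1 | step 2 | (2R,3S)-3-methyl-3-(4-methylpent-3-en-1-yl)oxirane-2-carbaldehyde | O=C[C@@H]1O[C@@]1(C)CCC=C(C)C
F2 | step 2 | (2S,3S)-2-methyl-2-(4-methylpent-3-en-1-yl)-3-vinyloxirane | C=C[C@@H]1O[C@@]1(C)CCC=C(C)C
F3 | step 9 | 3-isopropoxy-2-methyl-1,4-naphthoquinone carrying the acetonide side chain at C7 | CC1(C)O[C@H](CC/C(C)=C/CCc2ccc3c(c2)C(=O)C(C)=C(OC(C)C)C3=O)[C@@](C)(O1)CCC=C(C)C
F4 | step 9 | 3-hydroxy-2-methyl-1,4-naphthoquinone carrying the acetonide side chain at C7 | CC1(C)O[C@H](CC/C(C)=C/CCc2ccc3c(c2)C(=O)C(C)=C(O)C3=O)[C@@](C)(O1)CCC=C(C)C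
F5 | step 9 | 2-methyl-1,4-naphthoquinon-3-yl triflate carrying the acetonide side chain at C7 | CC1(C)O[C@H](CC/C(C)=C/CCc2ccc3c(c2)C(=O)C(C)=C(OS(=O)(=O)C(F)(F)F)C3=O)[C@@](C)(O1)CCC=C(C)C
F6 | step 9 | acetonide of 24 | CC1(C)O[C@H](CC/C(C)=C/CCc2ccc3c(c2)C(=O)C(C)=CC3=O)[C@@](C)(O1)CCC=C(C)C
F7 | step 10 | acetonide of 21 | CC1(C)O[C@H](CC/C(C)=C/CCc2ccc(cc2)C3(O)C=C(C)C3=O)[C@@](C)(O1)CCC=C(C)C
F8 | step 10 | trimethylsilyl ether of F7 at the ring carbinol | CC1(C)O[C@H](CC/C(C)=C/CCc2ccc(cc2)C3(O[Si](C)(C)C)C=C(C)C3=O)[C@@](C)(O1)CCC=C(C)C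
F9 | step 10 | 2-methyl-4-(trimethylsilyloxy)naphthalen-1-ol carrying the acetonide side chain at C7 | CC1(C)O[C@H](CC/C(C)=C/CCc2ccc3c(O[Si](C)(C)C)cc(C)c(O)c3c2)[C@@](C)(O1)CCC=C(C)C
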